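The target is cut at the interflavan bond C4–C8 and then across ring C of the upper flavan at O1–C2 and C3–C4. Ring C is read as a latent o-quinone methide: O1, C8a, C4a and C4 make a heterodiene, C2–C3 a styrene. One catalytic asymmetric oxa-[4+2] cycloaddition between a methoxy-o-quinone methide, formed in the flask from a salicylaldehyde and trimethyl orthoformate, and a catechol-derived styrene closes ring C through the O1–C2 and C3–C4 bonds, sets C2 and leaves a C4 methoxy group. That group, benzylic and activated by O1 and the 7-oxygen, is then ionised and replaced by C8 of unprotected (−)-epigallocatechin anti to the C2 aryl group; hydrogenolysis finishes the route.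

Key step: step 2

Remark on the chemistry: the sense of asymmetric induction of the chiral acid in step 2 is to be assigned by a test reaction, and the enantiomer that proves to favour the 2S product would be used.

Step 1
Reactants: 1 3,4-bis(benzyloxy)benzaldehyde
Product: 2 3,4-bis(benzyloxy)styrene
Conditions: Ph3PCH3Br, KOtBu, THF, 0 °C to rt
Reagents that add atoms: methyltriphenylphosphonium bromide, C[P+](c1ccccc1)(c1ccccc1)c1ccccc1.[Br-]
Why: Wittig methylenation of an aryl aldehyde by the non-stabilised ylide made in the flask should proceed cleanly, the benzyl ethers are inert to it and no stereocentre is formed.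

Step 2
Reactants: 2 3,4-bis(benzyloxy)styrene; 3 4-(benzyloxy)-2-hydroxybenzaldehyde
Product: 6 (2S,4S)-7-(benzyloxy)-2-[3,4-bis(benzyloxy)phenyl]-4-methoxychromane, via dimethyl acetal 4 (not isolated), via methoxy-o-quinone methide 5 (not isolated)
Conditions: HC(OMe)3 (1.5 equiv), 3,3'-bis(2,4,6-triisopropylphenyl)-1,1'-binaphthyl-2,2'-diyl N-triflylphosphoramide (5 mol%, whichever enantiomer leads to the 2S chromane), 5 Å molecular sieves, toluene, −30 °C
Reagents that add atoms: trimethyl orthoformate, COC(OC)OC
Why: Proposed new method: the chiral acid turns 3 and trimethyl orthoformate into acetal 4, which loses methanol to the (E)-methoxy-o-quinone methide 5, held by a hydrogen bond or as an ion pair with the chiral phosphoramide anion, and 5 adds to the electron-rich styrene 2 in an inverse-electron-demand, asynchronous oxa-Diels–Alder reaction in which C3–C4 forms first and the O1–C2 bond closes the ring. The closest known reaction types are the racemic Sc(OTf)3-catalysed three-component coupling of salicylaldehydes, trimethyl orthoformate and styrenes to 4-methoxy-2-arylchromans and the chiral phosphoric acid-catalysed enantioselective [4+2] cycloaddition of o-quinone methides from o-hydroxybenzyl alcohols with styrenes; what is untested is the enantioselective intermolecular reaction of an acetal-derived alkoxy-o-quinone methide. Ring C is the only ring closed, by intermolecular [4+2] cycloaddition of the heterodiene O1=C8a–C4a=C4 to C3=C2. C2 is set by the catalyst, whose 2,4,6-triisopropylphenyl groups should leave one face of bound 5 open to a styrene whose aryl group lies endo, and the same endo mode should place the C4 methoxy group cis to the aryl group, although C4 need not be controlled because it is ionised in step 3. Regioselectivity (CH2 of 2 to C4, the aryl-bearing carbon to O1) is secured by the polarisation of both partners, the para-benzyloxy group of 2 stabilising positive charge at C2, and the 4-benzyloxy group of 3 makes 5 a long-lived vinylogous ester that should react under catalyst control and not through a free oxocarbenium ion.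

Step 3
Reactants: 6 (2S,4S)-7-(benzyloxy)-2-[3,4-bis(benzyloxy)phenyl]-4-methoxychromane; 7 (−)-epigallocatechin
Product: 9 (2R,3R)-8-{(2S,4R)-7-(benzyloxy)-2-[3,4-bis(benzyloxy)phenyl]chroman-4-yl}-2-(3,4,5-trihydroxyphenyl)chromane-3,5,7-triol, via flavan-4-ylium cation 8 (not isolated)
Conditions: 7 (3 equiv), TsOH·H2O (10 mol%), THF/CH2Cl2, 0 °C, then chromatography
Reagents that add atoms: none
Why: Acid ionises the C4 methoxy group of 6 to cation 8, which is stabilised by O1 (ortho) and the 7-benzyloxy group (para), and Friedel–Crafts alkylation of the phloroglucinol ring A of 7 at C8, its usual site as a free phenol, should occur by pseudo-axial attack anti to the equatorial C2 aryl group, which sets C4 as R (2,4-trans) under substrate control, as in biomimetic proanthocyanidin couplings.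

Step 4
Reactants: 9 (2R,3R)-8-{(2S,4R)-7-(benzyloxy)-2-[3,4-bis(benzyloxy)phenyl]chroman-4-yl}-2-(3,4,5-trihydroxyphenyl)chromane-3,5,7-triol
Product: 10 (2R,3R)-8-[(2S,4R)-2-(3,4-dihydroxyphenyl)-7-hydroxychroman-4-yl]-2-(3,4,5-trihydroxyphenyl)chromane-3,5,7-triol
Conditions: H2 (1 atm), Pd(OH)2/C, THF/MeOH, rt, filtration under argon
Reagents that add atoms: none
Why: Catalytic hydrogenolysis should cleave the three aryl benzyl ethers, while the cyclic benzylic C2–O1 ethers of both pyran rings and the doubly benzylic C4–C8 bond are much slower to cleave over Pd(OH)2/C, so no stereocentre is touched.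

Compound list
1 | 3,4-bis(benzyloxy)benzaldehyde | O=Cc1ccc(OCc2ccccc2)c(OCc2ccccc2)c1 | starting material
2 | 3,4-bis(benzyloxy)styrene (1,2-bis(benzyloxy)-4-ethenylbenzene) | C=Cc1ccc(OCc2ccccc2)c(OCc2ccccc2)c1 | intermediate
3 | 4-(benzyloxy)-2-hydroxybenzaldehyde | O=Cc1ccc(OCc2ccccc2)cc1O | starting material
4 | 5-(benzyloxy)-2-(dimethoxymethyl)phenol, the dimethyl acetal of 3, formed in the flask | COC(OC)c1ccc(OCc2ccccc2)cc1O | intermediate
5 | (6E)-3-(benzyloxy)-6-(methoxymethylidene)cyclohexa-2,4-dien-1-one, the methoxy-o-quinone methide, formed in the flask | O=C1C=C(OCc2ccccc2)C=C/C1=C\OC | intermediate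
6 | (2S,4S)-7-(benzyloxy)-2-[3,4-bis(benzyloxy)phenyl]-4-methoxychromane (2,4-cis) | CO[C@H]1C[C@@H](c2ccc(OCc3ccccc3)c(OCc3ccccc3)c2)Oc2cc(OCc3ccccc3)ccc21 | intermediate
7 | (−)-epigallocatechin, (2R,3R)-2-(3,4,5-trihydroxyphenyl)chromane-3,5,7-triol | O[C@@H]1Cc2c(O)cc(O)cc2O[C@@H]1c1cc(O)c(O)c(O)c1 | starting material
8 | (2S)-7-(benzyloxy)-2-[3,4-bis(benzyloxy)phenyl]chroman-4-ylium, the C4 cation, formed in the flask | [CH+]1C[C@@H](c2ccc(OCc3ccccc3)c(OCc3ccccc3)c2)Oc2cc(OCc3ccccc3)ccc21 | intermediate
9 | (2R,3R)-8-{(2S,4R)-7-(benzyloxy)-2-[3,4-bis(benzyloxy)phenyl]chroman-4-yl}-2-(3,4,5-trihydroxyphenyl)chromane-3,5,7-triol | O(Cc1ccccc1)c1ccc2c(c1)O[C@H](c1ccc(OCc3ccccc3)c(OCc3ccccc3)c1)C[C@H]2c1c(O)cc(O)c2c1O[C@H](c1cc(O)c(O)c(O)c1)[C@H](O)C2 | intermediate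
10 | (2R,3R)-8-[(2S,4R)-2-(3,4-dihydroxyphenyl)-7-hydroxychroman-4-yl]-2-(3,4,5-trihydroxyphenyl)chromane-3,5,7-triol (CNP0211965.1) | Oc1ccc2c(c1)O[C@H](c1ccc(O)c(O)c1)C[C@H]2c1c(O)cc(O)c2c1O[C@H](c1cc(O)c(O)c(O)c1)[C@H](O)C2 | target

Total step count: 4. Longest linear sequence: 4 steps (1 to 2 to 6 to 9 to 10).

Steps most likely to fail

Step 2 (Proposed new method). The chiral acid may give poor facial selectivity at C2, or may oligomerise styrene 2 faster than the cycloaddition proceeds. The fallback uses known chemistry, sets out from 1 and comes back to the route at 9. Claisen–Schmidt condensation of 1 with commercial 1-[4-(benzyloxy)-2-hydroxyphenyl]ethanone (KOH, EtOH, rt) should give the chalcone (E)-1-[4-(benzyloxy)-2-hydroxyphenyl]-3-[3,4-bis(benzyloxy)phenyl]prop-2-en-1-one F1. A 6-endo oxa-Michael closure (NaOAc, EtOH, reflux), which forms the same O1–C2 bond, should then give the racemic flavanone 7-(benzyloxy)-2-[3,4-bis(benzyloxy)phenyl]chroman-4-one F2. Asymmetric transfer hydrogenation with kinetic resolution (RuCl(p-cymene)[(S,S)-N-tosyl-1,2-diphenylethylenediamine], HCO2H/Et3N, rt; the catalyst enantiomer that gives the 4S alcohol) is expected to reduce only the 2S ketone, anti to its aryl group. This should give the cis-flavan-4-ol (2S,4S)-7-(benzyloxy)-2-[3,4-bis(benzyloxy)phenyl]chroman-4-ol F3 and leave the 2R ketone behind, so at most half of F2 is used. F3 takes the place of 6 in step 3, ionises to the same cation 8 and should give 9.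

Step 3. Alkylation may occur at C6 instead of C8 of 7, facial selectivity at C4 may be incomplete, and the product may be alkylated again to oligomers. The fallback sets out from 7 and comes back to the route at 10. The five phenolic oxygens of 7 are benzylated (BnBr, K2CO3, DMF, 0 °C, under argon) to 5,7,3',4',5'-penta-O-benzyl-(−)-epigallocatechin F4. Coupling of excess F4 with 6 (TMSOTf cat., CH2Cl2, −78 °C), the C8-selective and kinetically controlled coupling known for benzylated flavan-3-ols, should give (2R,3R)-5,7-bis(benzyloxy)-8-{(2S,4R)-7-(benzyloxy)-2-[3,4-bis(benzyloxy)phenyl]chroman-4-yl}-2-[3,4,5-tris(benzyloxy)phenyl]chroman-3-ol F5. Hydrogenolysis of all eight benzyl ethers under the conditions of step 4 then gives 10.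

Step 4. The benzylic C2–O1 bonds may be opened by hydrogenolysis, the polyphenol may poison the catalyst and stall the cleavage, and the pyrogallol ring may be oxidised by air during work-up. The fallback sets out from 9 and comes back to the route at 10. The reductive cleavage is replaced by Lewis acid-mediated benzyl transfer to an arene scavenger (BCl3, pentamethylbenzene, CH2Cl2, −78 °C, then MeOH quench), which needs no hydrogen or metal catalyst and makes no new isolated compound.

Further compounds
F1 | step 2 | (E)-1-[4-(benzyloxy)-2-hydroxyphenyl]-3-[3,4-bis(benzyloxy)phenyl]prop-2-en-1-one | O=C(/C=C/c1ccc(OCc2ccccc2)c(OCc2ccccc2)c1)c1ccc(OCc2ccccc2)cc1O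
F2 | step 2 | rac-7-(benzyloxy)-2-[3,4-bis(benzyloxy)phenyl]chroman-4-one | O=C1CC(c2ccc(OCc3ccccc3)c(OCc3ccccc3)c2)Oc2cc(OCc3ccccc3)ccc21
F3 | step 2 | (2S,4S)-7-(benzyloxy)-2-[3,4-bis(benzyloxy)phenyl]chroman-4-ol | O[C@H]1C[C@@H](c2ccc(OCc3ccccc3)c(OCc3ccccc3)c2)Oc2cc(OCc3ccccc3)ccc21
F4 | step 3 | (2R,3R)-5,7-bis(benzyloxy)-2-[3,4,5-tris(benzyloxy)phenyl]chroman-3-ol | O[C@@H]1Cc2c(OCc3ccccc3)cc(OCc3ccccc3)cc2O[C@@H]1c1cc(OCc2ccccc2)c(OCc2ccccc2)c(OCc2ccccc2)c1
F5 | step 3 | (2R,3R)-5,7-bis(benzyloxy)-8-{(2S,4R)-7-(benzyloxy)-2-[3,4-bis(benzyloxy)phenyl]chroman-4-yl}-2-[3,4,5-tris(benzyloxy)phenyl]chroman-3-ol | O(Cc1ccccc1)c1ccc2c(c1)O[C@H](c1ccc(OCc3ccccc3)c(OCc3ccccc3)c1)C[C@H]2c1c(OCc3ccccc3)cc(OCc3ccccc3)c2c1O[C@H](c1cc(OCc3ccccc3)c(OCc3ccccc3)c(OCc3ccccc3)c1)[C@H](O)C2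
F0 | step 4 | none | none
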